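**Retrosynthetic overview**
1. C13–C14: the enone-ketol is cut into a 2-lithio-1-alkene (Shapiro reaction on a C13 methyl ketone) and a glycolic Weinreb amide.
2. C4: the CO2H/CH3 pair comes from α-face methylation and then oxidation of a C4 formyl group.
3. Key cut C4–C5 (C9–C10 and C8–O close in the same operation): one-electron oxidation of a chiral enamine makes the aldehyde α-carbon electrophilic, and it is joined to the nucleophilic alkene carbon C5 of an acyclic E,E-dienyl keto aldehyde.
4. Ring order: ring A, then ring B, then a temporary dihydropyran ring C (C8–O–C13) that masks the alcohol and the ketone and is opened later.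
5. The keto aldehyde comes from (E)-geranylacetone (13 carbons) and a four-carbon acetal Grignard reagent, through terminal allylic oxidation and the bromide.

Numbering: labdane numbering is used throughout. C1–C10 form the decalin and C11–C16 the side chain (C16 is the methylene carbon). C17 sits on C8, C18 (α) and C19 (β) on C4, and C20 on C10.

Assumption: the (2S,5S)-imidazolidinone is taken to give the drawn normal-labdane series, by the usual model (bond formation on the enamine face away from the benzyl group, formyl-bearing carbon equatorial in the chair); if the sense proves opposite, the equally available (2R,5R) catalyst is used.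

**Step 1**
Reactants: 1 (E)-geranylacetone
Product: 2 geranylacetone ethylene ketal [2-[(3E)-4,8-dimethylnona-3,7-dien-1-yl]-2-methyl-1,3-dioxolane]
Conditions: HOCH2CH2OH, p-TsOH (cat.), PhH, reflux, Dean–Stark
Reagents that add atoms: ethylene glycol, OCCO
Why: Acid-catalysed ketalisation with azeotropic water removal masks the only carbonyl against the Grignard reagent of step 4, leaves both trisubstituted alkenes untouched and creates no stereocentre.

**Step 2**
Reactants: 2 geranylacetone ethylene ketal
Product: 3 (2E,6E)-2,6-dimethyl-9-(2-methyl-1,3-dioxolan-2-yl)nona-2,6-dien-1-ol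
Conditions: SeO2 (0.3 equiv), t-BuOOH (3 equiv), salicylic acid (cat.), CH2Cl2, 0 °C to rt
Reagents that add atoms: tert-butyl hydroperoxide, CC(C)(C)OO (oxygen relayed through catalytic SeO2, O=[Se]=O)
Why: Catalytic SeO2/t-BuOOH allylic oxidation (ene reaction, then [2,3]-shift) prefers the terminal gem-dimethyl alkene and oxidises only the methyl trans to the chain, so the new allylic alcohol is E and the inner E-alkene and the ketal survive.

**Step 3**
Reactants: 3 allylic alcohol
Product: 4 2-[(3E,7E)-9-bromo-4,8-dimethylnona-3,7-dien-1-yl]-2-methyl-1,3-dioxolane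
Conditions: CBr4, PPh3, CH2Cl2, 0 °C (used crude)
Reagents that add atoms: carbon tetrabromide, BrC(Br)(Br)Br
Why: The neutral Appel reaction replaces the primary allylic OH by Br through SN2 on the oxyphosphonium ion, without acid that would open the ketal and without allylic transposition or E/Z erosion.

**Step 4**
Reactants: 4 allylic bromide; 5 2-(3-chloropropyl)-1,3-dioxolane
Product: 7 bis-acetal 2-[(3E,7E)-12-(1,3-dioxolan-2-yl)-4,8-dimethyldodeca-3,7-dien-1-yl]-2-methyl-1,3-dioxolane, via Grignard reagent 6 (not isolated)
Conditions: 5, Mg, BrCH2CH2Br (cat.), THF, reflux; then 4, Li2CuCl4 (5 mol %), THF, −78 to 0 °C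
Reagents that add atoms: 5 2-(3-chloropropyl)-1,3-dioxolane, ClCCCC1OCCO1 (delivered as 6)
Why: Kochi-type copper-catalysed sp3–sp3 coupling of a Grignard reagent with a primary allylic bromide proceeds at the α-carbon (SN2) with retention of the E geometry, both acetals are inert, and C2, C3, C4 and C19 are installed in one step.

**Step 5**
Reactants: 7 bis-acetal
Product: 8 (6E,10E)-6,10-dimethyl-14-oxopentadeca-6,10-dienal
Conditions: 1 M HCl, THF, rt
Reagents that add atoms: water, O
Why: Aqueous-acid acetal hydrolysis releases the aldehyde and the ketone together, and dilute acid at room temperature does not protonate the trisubstituted alkenes.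

**Step 6 (key step)**
Reactants: 8 keto aldehyde
Product: 11 tricyclic enol-ether aldehyde 8α,13-epoxy-14,15,19-trinorlabd-12-en-18-al (4α-CHO 4β-H 5α-H 9α-H 8β-Me 10β-Me), via catalyst-bound enamine 9 (not isolated), via oxocarbenium trifluoroacetate 10 (not isolated)
Conditions: (2S,5S)-5-benzyl-2-tert-butyl-3-methylimidazolidin-4-one·TFA (30 mol %), Cu(OTf)2 (2.5 equiv, slow addition), CF3CO2Na (2 equiv), TFA (3 equiv), i-PrCN/DME, rt, 17 h; then Et3N, 0 °C; Et3N-washed silica
Reagents that add atoms: none
Why: Proposed new method: condensation of 8 with the imidazolidinone gives E-enamine 9, and one-electron oxidation by Cu(OTf)2 turns its normally nucleophilic α-carbon C4 into an electrophilic three-π-electron radical cation (an enolonium-type synthon) that bonds to the equally nucleophilic C5 of the C5=C10 alkene on the face left open by the benzyl group; chair–chair 6-endo/6-endo closure of the E,E-diene (ring A, then ring B) sets 5α-H, 10β-Me and 9α-H, a second oxidation by divalent copper converts the tertiary C8 radical into the cation, and the C13 ketone oxygen captures it from the equatorial α face (the β face is blocked by the axial C20 methyl) to give 10, which loses H-12 to base; the closest known reaction types are the arene-terminated organo-SOMO enantioselective polyene cyclisation of aldehydes and the ketone-terminated acid cyclisation of farnesylacetone to sclareol oxide.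

**Step 7**
Reactants: 11 tricyclic enol-ether aldehyde
Product: 12 8α,13-epoxy-14,15-dinorlabd-12-en-19-al (4α-Me, 4β-CHO axial)
Conditions: KOt-Bu (1.5 equiv), MeI (5 equiv), THF/t-BuOH, 0 °C to rt
Reagents that add atoms: iodomethane, CI
Why: Alkylation of the exocyclic aldehyde enolate takes MeI from the equatorial α face because the β face is screened by the 1,3-diaxial C20 methyl, so both C4 epimers of 11 converge on the 4α-methyl/4β-formyl quaternary centre, while the base-stable enol ether keeps the C13 ketone from being enolised.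

**Step 8**
Reactants: 12 methylated enol-ether aldehyde
Product: 14 8α-hydroxy-13-oxo-14,15-dinorlabdan-19-oic acid, via hydroxy keto aldehyde 13 (not isolated)
Conditions: 1 M HCl (cat.), THF/H2O, rt, 1 h; then NaClO2, NaH2PO4, 2-methyl-2-butene (30 equiv), t-BuOH/H2O, rt
Reagents that add atoms: water, O; sodium chlorite, [Na+].[O-]Cl=O
Why: Enol-ether hydrolysis cleaves only the C13–O bond, so the C8 configuration is kept, and it removes the chlorine-sensitive alkene before the Pinnick oxidation converts the hindered non-enolisable axial aldehyde into the C19 acid without touching the ketone or the tertiary alcohol.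

**Step 9**
Reactants: 14 hydroxy keto acid
Product: 15 (E)-13-(2,4,6-triisopropylbenzenesulfonyl)hydrazone of 14
Conditions: 2,4,6-(i-Pr)3C6H2SO2NHNH2 (1.1 equiv), MeCN, rt (crystallise)
Reagents that add atoms: 2,4,6-triisopropylbenzenesulfonohydrazide, CC(C)c1cc(C(C)C)c(S(=O)(=O)NN)c(C(C)C)c1
Why: Hydrazone condensation occurs at the only ketone (any hemiketal or enol-ether form of 14 funnels to the same product), places the sulfonamide nitrogen syn to the methyl group, and gives a crystalline compound whose recrystallisation raises the ee.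

**Step 10**
Reactants: 15 trisylhydrazone; 16 2-hydroxy-N-methoxy-N-methylacetamide
Product: 19 8α,15-dihydroxy-14-oxolabd-13(16)-en-19-oic acid (target), via trilithiated vinyllithium 17 (not isolated), via lithium alkoxide of the amide 18 (not isolated)
Conditions: 15, n-BuLi (4.2 equiv), TMEDA, THF, −78 to 0 °C (N2 evolution), back to −78 °C; add 18 [from 16, n-BuLi (1.0 equiv), THF, −78 °C]; −78 to −20 °C; inverse quench into cold 1 M HCl
Reagents that add atoms: 16 2-hydroxy-N-methoxy-N-methylacetamide, CON(C)C(=O)CO (delivered as 18)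
Why: The Shapiro reaction deprotonates the methyl group syn to the N-anion and, after loss of sulfinate and N2, turns the former carbonyl carbon C13 into the 2-lithio-1-alkene 17 (carboxylate and alkoxide are protected as lithium salts); 17 acylates the Weinreb amide once through the stable chelate, the cold acidic inverse quench protonates the liberated amine before it can add to the new enone, and no stereocentre is epimerisable under these conditions.

**Compound list**
1 | (E)-geranylacetone, (5E)-6,10-dimethylundeca-5,9-dien-2-one | CC(=O)CC/C=C(\C)CCC=C(C)C | starting material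
2 | 2-[(3E)-4,8-dimethylnona-3,7-dien-1-yl]-2-methyl-1,3-dioxolane | CC1(CC/C=C(\C)CCC=C(C)C)OCCO1 | intermediate
3 | (2E,6E)-2,6-dimethyl-9-(2-methyl-1,3-dioxolan-2-yl)nona-2,6-dien-1-ol | CC1(CC/C=C(\C)CC/C=C(\C)CO)OCCO1 | intermediate
4 | 2-[(3E,7E)-9-bromo-4,8-dimethylnona-3,7-dien-1-yl]-2-methyl-1,3-dioxolane | CC1(CC/C=C(\C)CC/C=C(\C)CBr)OCCO1 | intermediate
5 | 2-(3-chloropropyl)-1,3-dioxolane | ClCCCC1OCCO1 | starting material
6 | [3-(1,3-dioxolan-2-yl)propyl]magnesium chloride (not isolated) | Cl[Mg]CCCC1OCCO1 | intermediate
7 | 2-[(3E,7E)-12-(1,3-dioxolan-2-yl)-4,8-dimethyldodeca-3,7-dien-1-yl]-2-methyl-1,3-dioxolane | CC1(CC/C=C(\C)CC/C=C(\C)CCCCC2OCCO2)OCCO1 | intermediate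
8 | (6E,10E)-6,10-dimethyl-14-oxopentadeca-6,10-dienal | CC(=O)CC/C=C(\C)CC/C=C(\C)CCCCC=O | intermediate
9 | E-enamine of 8 with the (2S,5S)-imidazolidinone (not isolated) | CC(=O)CC/C=C(\C)CC/C=C(\C)CCC/C=C/N1[C@@H](Cc2ccccc2)C(=O)N(C)[C@H]1C(C)(C)C | intermediate
10 | C13 oxocarbenium trifluoroacetate of the cyclised aldehyde (not isolated) | CC=1CC[C@@H]2[C@@]3(C)CCC[C@@H](C=O)[C@@H]3CC[C@@]2(C)[O+]=1.[O-]C(=O)C(F)(F)F | intermediate
11 | 8α,13-epoxy-14,15,19-trinorlabd-12-en-18-al (4α-CHO, 4β-H, 5α-H, 9α-H, 8β-Me, 10β-Me) | CC1=CC[C@@H]2[C@@]3(C)CCC[C@@H](C=O)[C@@H]3CC[C@@]2(C)O1 | intermediate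
12 | 8α,13-epoxy-14,15-dinorlabd-12-en-19-al (4α-Me, 4β-CHO) | CC1=CC[C@@H]2[C@@]3(C)CCC[C@](C)(C=O)[C@@H]3CC[C@@]2(C)O1 | intermediate
13 | 8α-hydroxy-13-oxo-14,15-dinorlabdan-19-al (not isolated) | CC(=O)CC[C@@H]1[C@@]2(C)CCC[C@](C)(C=O)[C@@H]2CC[C@@]1(C)O | intermediate
14 | 8α-hydroxy-13-oxo-14,15-dinorlabdan-19-oic acid | CC(=O)CC[C@@H]1[C@@]2(C)CCC[C@](C)(C(=O)O)[C@@H]2CC[C@@]1(C)O | intermediate
15 | (E)-13-(2,4,6-triisopropylbenzenesulfonyl)hydrazone of 14 | C/C(=N\NS(=O)(=O)c1c(C(C)C)cc(C(C)C)cc1C(C)C)CC[C@@H]1[C@@]2(C)CCC[C@](C)(C(=O)O)[C@@H]2CC[C@@]1(C)O | intermediate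
16 | 2-hydroxy-N-methoxy-N-methylacetamide | CON(C)C(=O)CO | starting material
17 | 13-lithio-13(16)-ene, lithium 8-alkoxide, lithium 19-carboxylate (not isolated) | [Li]C(=C)CC[C@@H]1[C@@]2(C)CCC[C@](C)(C(=O)O[Li])[C@@H]2CC[C@@]1(C)O[Li] | intermediate
18 | lithium alkoxide of 16 (not isolated) | CON(C)C(=O)CO[Li] | intermediate
19 | 8α,15-dihydroxy-14-oxolabd-13(16)-en-19-oic acid (CNP0196657.1) | C=C(CC[C@@H]1[C@@]2(C)CCC[C@](C)(C(=O)O)[C@@H]2CC[C@@]1(C)O)C(=O)CO | target

**Totals**
Total step count: 10. Longest linear sequence: 10 steps (1 to 19). The reagents 6 and 18 are made in the flask within steps 4 and 10.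

**Three steps most likely to fail**

Step 6. The first risk is that the tertiary C10 radical or cation ends by proton loss before ring B closes. The second is that C8 is taken by the nitrile solvent, by trifluoroacetate or by β-hydrogen loss instead of by the ketone oxygen. The third is that the ee stays below about 90 %, which the recrystallisation of 15 can correct.
The fallback sets out from 8 and comes back at 11 by separating the radical stage from the polar stage. The same enamine oxidation is run with Cu(OAc)2 as co-oxidant, so that the C8 radical ends by β-hydrogen loss and gives the exocyclic alkene 13-oxo-14,15,19-trinorlabd-8(17)-en-18-al F1. A separate Brønsted-acid cycloisomerisation (Amberlyst 15 or catalytic TfOH, CH2Cl2, −20 °C) then protonates the alkene at C17 and lets the ketone oxygen close on the α face of C8 to give 11.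

Step 10. The tetra-anion of 15 may be too insoluble to deliver 17 cleanly, and the alkoxide-bearing amide 18 may acylate slowly.
The fallback sets out from 14 and comes back at 19 with the polarity at C13 reversed. Hydrazine hydrate (EtOH, Et3N) gives the simple hydrazone of the hydroxy keto acid F4. Iodine with 1,1,3,3-tetramethylguanidine (THF, 0 °C, Barton vinyl iodide synthesis) gives 8α-hydroxy-13-iodo-14,15-dinorlabd-13(16)-en-19-oic acid F5. A carbonylative Stille coupling (CO 1 atm, Bu3SnCH2OH, Pd(PPh3)4 as the zerovalent palladium source, LiCl, THF, 50 °C) then inserts C14 as CO and transfers the hydroxymethyl group to give 19 directly, tolerating the free acid and alcohol.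

Step 7. Hindered aldehyde enolates can O-methylate or undergo aldol reactions.
The fallback sets out from 11 and comes back at 14 by moving the alkylation to the acid oxidation level. AgNO3/NaOH (aqueous EtOH, basic, so the enol ether survives) oxidises 11 to 8α,13-epoxy-14,15,19-trinorlabd-12-en-18-oic acid F2. LDA (2.2 equiv, THF, 0 °C) followed by MeI methylates the enediolate from the same equatorial α face to give 8α,13-epoxy-14,15-dinorlabd-12-en-19-oic acid F3. Dilute HCl in THF then opens the enol ether to 14.

**Further compounds**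
F1 | step 6 | 13-oxo-14,15,19-trinorlabd-8(17)-en-18-al | CC(=O)CC[C@@H]1[C@@]2(C)CCC[C@@H](C=O)[C@@H]2CCC1=C
F2 | step 7 | 8α,13-epoxy-14,15,19-trinorlabd-12-en-18-oic acid | CC1=CC[C@@H]2[C@@]3(C)CCC[C@@H](C(=O)O)[C@@H]3CC[C@@]2(C)O1
F3 | step 7 | 8α,13-epoxy-14,15-dinorlabd-12-en-19-oic acid | CC1=CC[C@@H]2[C@@]3(C)CCC[C@](C)(C(=O)O)[C@@H]3CC[C@@]2(C)O1
F4 | step 10 | 13-hydrazone of 8α-hydroxy-13-oxo-14,15-dinorlabdan-19-oic acid | C/C(=N\N)CC[C@@H]1[C@@]2(C)CCC[C@](C)(C(=O)O)[C@@H]2CC[C@@]1(C)O
F5 | step 10 | 8α-hydroxy-13-iodo-14,15-dinorlabd-13(16)-en-19-oic acid | C=C(I)CC[C@@H]1[C@@]2(C)CCC[C@](C)(C(=O)O)[C@@H]2CC[C@@]1(C)O
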